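## The problem

Compound 21 is a 1,7-diarylheptanoid. Its chain is numbered from C1 (bearing the guaiacyl ring) to C7 (the benzylic CH2 of the 4-hydroxyphenyl unit), and an oxygen bridge between C1 and C5 folds C1–C5 into an oxane with a hydroxyl at C3 and the side chain C6(OH)–C7H2–aryl at C5.

- The aryl group and the side chain lie on opposite faces of the ring, so one must be axial. This 2,6-trans oxane is the less stable arrangement and has to be made under kinetic control and kept from equilibrating.
- There are four stereocentres (1S,3S,5S,6S). C1 and C5 face each other only across the ring oxygen, so ordinary acyclic 1,3-induction cannot relate them. C5 can control C6 directly, and C1 together with C5 must control C3, whose hydroxyl is cis to the aryl group.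
- Several groups are fragile. C1–O is a benzylic ether of a para-oxygenated arene, which ionises in strong acid and can be hydrogenolysed. Any intermediate with a carbonyl at C3 is a β-alkoxy ketone that can open to an aryl-conjugated enone and re-close as the cis isomer. The C5 hydrogen is acidic whenever C6 is a carbonyl, and both phenols need masking.
- The enabling feature is that C5 carries both the ring oxygen and C6. With C6 at the carboxyl level, C5 is the α-carbon of an α-alkoxy acid whose ether oxygen sits on C1.
- If that carboxyl is tied as a lactone to an oxygen on C2 and C3=C4 is a vinyl group, the enol form contains the allyl vinyl ether C5=C6(O)–O–C2–C3=C4. A [3,3] shift then joins C5 to C4, closes the ring O–C1–C2=C3–C4–C5, and lets the C1 stereocentre decide the configuration at C5.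

## Retrosynthesis

**21 from 20.** The last cut removes three O–benzyl bonds: two on the phenols and one on the C6 oxygen. Benzyl ethers are chosen for the phenols because they survive bases, hydrides and organometallics; the third is placed on C6 so that one hydrogenolysis finishes the synthesis. The forward step must spare the ring C1–O bond, a hindered dialkyl benzylic ether that is cleaved more slowly than aryl benzyl ethers.

**20 from 19, and 19 from 18.** The C3 carbinol is traced to the C3 ketone 19 and that to the C2=C3 alkene of dihydropyran 18. The alkene is what the sigmatropic step leaves behind. Hydroboration or epoxide opening would be expected to put oxygen on C2, next to the allylic ether carbon. Wacker-type hydroxypalladation attacks the alkene carbon remote from the allylic oxygen and gives the C3 ketone. The forward reduction must deliver hydride to the face away from the aryl group; a bulky hydride is chosen for this. Ketone 19 is the one intermediate that can epimerise to the cis ring, so it exists for two mild steps only.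

**18 from 17, and 17 from 16.** The C6–O benzyl bond and then the C6–H bond are cut, leading to benzyl ketone 16. An α-alkoxy ketone with the ring oxygen on C5 should be reduced in the Felkin–Anh sense to the 5,6-syn alcohol, which is the (6S) configuration needed. The alternative of adding the benzyl nucleophile to a C6 aldehyde was set aside because a 2-formyl dihydropyran is more easily epimerised at C5. The C6 hydroxyl is capped before the oxidation because a free hydroxyl two carbons from the alkene could add to it under palladium.

**16 from 13 and 15, 13 from 11.** The C6–C7 bond is cut between Weinreb amide 13 and benzylic Grignard reagent 15, made from chloride 14. The amide comes from acid 11. This puts the whole second aryl unit on in one step and leaves C6 at the ketone level without over-addition. It asks only that C5 not epimerise, which the chelated adduct and an amide (not an ester) should secure.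

**11 from 8 (key disconnection).** Cutting C4–C5 and re-forming the ester C–O bond turns the 2,6-trans dihydropyran acid 11 into the cis-5-aryl-6-vinyl-1,4-dioxan-2-one 8, by way of its silyl ketene acetal 9 and silyl ester 10. Against a C-glycosylation-type addition to an oxocarbenium ion, or an oxa-Michael closure, this cut has two advantages. The trans relation follows stereospecifically from the cis relation in 8 and not from a kinetic preference. The ring is formed with no carbonyl at C3, so it cannot equilibrate. The precursor is much simpler: one ring, two adjacent stereocentres that are both carbinol carbons, and no stereocentre at C5.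

**8 from 7, 6 and 5.** The lactone C–O bond and the ether O–CH2 bond are cut, taking out a two-carbon acetate unit and leaving the anti diol derivative 5. The ether oxygen must be the benzylic one and the ester oxygen the allylic one, or there is no allyl vinyl ether. A free diol offers no reliable way to tell a benzylic from an allylic secondary hydroxyl. In 5 the allylic oxygen therefore arrives silylated and only the benzylic hydroxyl is free. The acetate unit is attached by carbenoid O–H insertion under neutral conditions (ester 6), so the silyl group cannot migrate. Fluoride and mild acid then close the lactone through hydroxy ester 7. Strong acid is avoided throughout because of the electron-rich benzylic ether.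

**5 from 2 and 3, 2 from 1.** The bond between the two carbinol carbons is cut to give aldehyde 3 and the (E)-γ-silyloxyallylboronate 2. The closed transition state of allylboration translates the E geometry into the anti relation. A chiral phosphoric acid sets the absolute configuration on a non-enolisable aldehyde. Boronate 2 is one isomerisation step from the purchasable vinylboronate 1. All carbons of 8 except the acetate unit are then in place after one C–C bond formation.

## Roads not taken

**Alternative 1:** The chain is cut at C4–C5 and C2–C3 and assembled by an aldolase. 2-Deoxyribose-5-phosphate aldolase would add two molecules of acetaldehyde A2 in sequence to chloroacetaldehyde A1, and the adduct closes through the C5 oxygen to lactol A3.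
- Merits: C3 and C5 are set together, with the correct absolute and trans relative configuration, in one protecting-group-free step from two-carbon feedstocks. In this respect it is better than the chosen plan, which creates the C3 carbinol last and with its least certain selectivity.
- Weak points: A3 carries neither aryl group and no oxygen on C6. The chloromethyl carbon must be raised to an aldehyde and extended by the benzyl unit with 5,6-syn control. The guaiacyl group must be delivered to the anomeric carbon C1 trans to the C5 substituent; this is a kinetic axial arylation of a 2-deoxy oxocarbenium ion, which can revert to the equatorial (cis) product with an electron-rich arene.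
- Comparison: the ring core comes in one step, but a long tail of oxidation-state and C–C work follows. The chosen plan puts the aryl group and the C6 carbon on the ring in the ring-forming event and fixes the trans relation stereospecifically.

**Alternative 2:** The cut is at C3–C4 and at the C5 oxygen. Oxime A4 is converted into nitrile oxide A5, which adds to the terminal alkene of the tyrosine-derived allylic ether A6 to give isoxazoline A7, a masked β-hydroxy ketone.
- Merits: it is more convergent than the chosen plan. Two fragments of similar size, each already carrying its aryl group, are joined mid-route, and C6 comes from the chiral pool.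
- Weak points: face selectivity of nitrile oxide addition to a chiral allylic ether is usually modest. The new C5 oxygen in A7 has the configuration opposite to the target, so the ring would have to be closed by displacement at C5 with inversion by the C1 oxygen. That is a substitution at a secondary carbon flanked by the C6 ether, open to elimination. It also requires N–O cleavage, a 1,3-controlled reduction at C3 and differentiation of the C3 and C5 hydroxyls.
- Comparison: convergence favours this road. The chosen plan sets against it one stereospecific step for C5 in place of three separate selectivity problems (cycloaddition face, C3 reduction, invertive ring closure).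

**Alternative 3:** The cut is at C4–C5 and O–C1. The (S)-2-benzyloxy aldehyde A8 and 1-methoxy-3-(trimethylsilyloxy)buta-1,3-diene A9 combine under magnesium chelation, and acid treatment gives dihydropyranone A10.
- Merits: chelation sets C5 syn to C6 in the ring-forming step, C6 comes from tyrosine, and the C3 carbonyl is already present. Conjugate addition of the guaiacyl group would then give the 2,6-trans ketone by axial attack. This road is shorter than the chosen plan by about four steps and equally simple in its reagents.
- Weak points: A8 is an enolisable α-alkoxy aldehyde, and every stereocentre of the target would hang on its enantiomeric purity. The trans relation is created by a kinetically controlled conjugate addition that passes through the enolate of the very β-alkoxy ketone that can open and re-close to the cis ring. The C3 reduction problem is the same as in the chosen plan.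
- Comparison: on step count this road is better. The chosen plan sets against it a catalytic source of absolute configuration on a non-enolisable aldehyde, a stereospecific (not merely selective) origin of the trans relation in a ring that has no C3 carbonyl when it is formed, and a C6 carboxyl that lets the second aryl unit be varied late.

Key step: step 5

Remark on the chemistry: the face selectivity of the phosphoric acid in step 2 is assumed to follow the parent allyl- and crotylboronates, that is, the (S)-acid is assumed to send the allyl unit to the Si face of the aryl aldehyde; if the silyloxy reagent behaved otherwise, the (R)-acid would be used.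

## Route

Step 1
Reactants: 1 tert-butyldimethyl{[(2E)-3-(4,4,5,5-tetramethyl-1,3,2-dioxaborolan-2-yl)prop-2-en-1-yl]oxy}silane
Product: 2 tert-butyldimethyl{[(1E)-3-(4,4,5,5-tetramethyl-1,3,2-dioxaborolan-2-yl)prop-1-en-1-yl]oxy}silane
Conditions: [Ir(cod)(PPh2Me)2]PF6 (2 mol%, activated with H2, then degassed), THF, rt
Reagents that add atoms: none
Why: Iridium-hydride olefin isomerisation (the allyl ether to enol ether type, with a cationic monovalent iridium precatalyst) moves the double bond out of conjugation with boron into conjugation with oxygen; the silyl enol ether is the thermodynamic sink and the addition–elimination pathway should give the E isomer needed for the anti relation in step 2.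

Step 2
Reactants: 2 tert-butyldimethyl{[(1E)-3-(4,4,5,5-tetramethyl-1,3,2-dioxaborolan-2-yl)prop-1-en-1-yl]oxy}silane; 3 4-(benzyloxy)-3-methoxybenzaldehyde
Product: 5 (1R,2S)-1-[4-(benzyloxy)-3-methoxyphenyl]-2-[(tert-butyldimethylsilyl)oxy]but-3-en-1-ol, via pinacol borate ester 4 (not isolated)
Conditions: (S)-TRIP phosphoric acid (5 mol%), 4 Å MS, PhMe, −30 °C; aq. NaHCO3
Reagents that add atoms: none
Why: Chiral-phosphoric-acid-catalysed allylboration through a closed chair (Zimmerman–Traxler) transition state; the E silyloxy group sits equatorial, so the two oxygens come out anti (C2 set by alkene geometry), and the acid, hydrogen-bonded to a boronate oxygen and the formyl hydrogen, should direct attack to the Si face (C1 set by the catalyst). Aqueous work-up hydrolyses the B–O bond of 4.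

Step 3
Reactants: 5 (1R,2S)-1-[4-(benzyloxy)-3-methoxyphenyl]-2-[(tert-butyldimethylsilyl)oxy]but-3-en-1-ol
Product: 6 ethyl 2-{[(1R,2S)-1-[4-(benzyloxy)-3-methoxyphenyl]-2-[(tert-butyldimethylsilyl)oxy]but-3-en-1-yl]oxy}acetate
Conditions: Rh2(OAc)4 (1 mol%), ethyl diazoacetate (2 equiv, slow addition), CH2Cl2, rt
Reagents that add atoms: ethyl diazoacetate, CCOC(=O)C=[N+]=[N-]
Why: Rhodium-carbenoid O–H insertion alkylates the only free hydroxyl under neutral conditions, so the ether oxygen is unambiguously the benzylic one and no base is present to move the silyl group; O–H insertion should outrun cyclopropanation of the hindered allylic alkene. No stereocentre is touched.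

Step 4
Reactants: 6 ethyl 2-{[(1R,2S)-1-[4-(benzyloxy)-3-methoxyphenyl]-2-[(tert-butyldimethylsilyl)oxy]but-3-en-1-yl]oxy}acetate
Product: 8 (5R,6S)-5-[4-(benzyloxy)-3-methoxyphenyl]-6-ethenyl-1,4-dioxan-2-one, via hydroxy ester 7 (not isolated)
Conditions: Bu4NF, AcOH, THF, 0 °C to rt; then PPTS (cat.), PhMe, 70 °C
Reagents that add atoms: none
Why: Buffered fluoride desilylation frees the allylic hydroxyl, and mild acid-catalysed transesterification (lactonisation with loss of ethanol) closes the six-membered lactone; pyridinium tosylate is used because the electron-rich benzylic ether would ionise in strong acid. The anti diol becomes the cis-5,6-disubstituted ring with both stereocentres unchanged.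

Step 5
Reactants: 8 (5R,6S)-5-[4-(benzyloxy)-3-methoxyphenyl]-6-ethenyl-1,4-dioxan-2-one
Product: 11 (2S,6S)-6-[4-(benzyloxy)-3-methoxyphenyl]-3,6-dihydro-2H-pyran-2-carboxylic acid, via silyl ketene acetal 9 (not isolated), via trimethylsilyl ester 10 (not isolated)
Conditions: Me3SiCl/Et3N, then LiN(i-Pr)2, THF, −100 to 23 °C; PhMe, 80 °C; then H2O, pH 3
Reagents that add atoms: none
Why: Deprotonation at the lactone CH2 with the silyl chloride already present gives ring-bound silyl ketene acetal 9, in which the enol carbon (C5), the ester oxygen, the vinyl-bearing carbon and the vinyl group form an allyl vinyl ether. The concerted suprafacial [3,3] shift joins the enol carbon to the vinyl terminus (C4–C5) while the lactone O–C bond breaks, leaving silyl ester 10, which hydrolyses to 11. The closest known reaction is the Ireland–Claisen ring contraction of 6-alkenyl-1,4-dioxan-2-ones to dihydropyran-2-carboxylic acids. The dihydropyran is closed pericyclically: because the ketene acetal is held inside the six-membered ring, the transition state is a boat with a bicyclo[2.2.2]-like shape, and the new ring (ring O, C1, C2, C3, C4, C5) forms as the old one opens. The new stereocentre C5 is controlled by C1: the vinyl group can reach the enol carbon only on its own face, the aryl group is cis to the vinyl group in 8, and so the carboxyl group ends on the face opposite the aryl group (2,6-trans); the stereocentre at the vinyl-bearing carbon is consumed as it becomes C2 of the alkene. The selectivity needed is silylation of the enolate before it can fragment, plus complete transfer of the cis relation, and the ring constraint secures the latter by allowing neither a chair alternative nor an antarafacial path. The cis isomer is also the favourable substrate, since its reactive half-chair has the vinyl group pseudoaxial and the aryl group pseudoequatorial.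

Step 6
Reactants: 11 (2S,6S)-6-[4-(benzyloxy)-3-methoxyphenyl]-3,6-dihydro-2H-pyran-2-carboxylic acid
Product: 13 (2S,6S)-6-[4-(benzyloxy)-3-methoxyphenyl]-N-methoxy-N-methyl-3,6-dihydro-2H-pyran-2-carboxamide, via acyl imidazole 12 (not isolated)
Conditions: CDI, CH2Cl2, rt; then MeNH(OMe)·HCl, rt
Reagents that add atoms: N,O-dimethylhydroxylamine hydrochloride, CNOC.Cl
Why: Weinreb amide formation through the acyl imidazole is close to neutral, so the α-alkoxy stereocentre C5 should not epimerise, and the amide sets up a clean single addition in step 7.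

Step 7
Reactants: 13 (2S,6S)-6-[4-(benzyloxy)-3-methoxyphenyl]-N-methoxy-N-methyl-3,6-dihydro-2H-pyran-2-carboxamide; 14 4-(benzyloxy)benzyl chloride
Product: 16 2-[4-(benzyloxy)phenyl]-1-[(2S,6S)-6-[4-(benzyloxy)-3-methoxyphenyl]-3,6-dihydro-2H-pyran-2-yl]ethan-1-one, via benzylic Grignard reagent 15 (not isolated)
Conditions: 14, Mg, THF (dilute), 0 °C; then 13, THF, −20 to 0 °C; aq. NH4Cl
Reagents that add atoms: none
Why: Weinreb ketone synthesis: the five-membered magnesium chelate of the adduct survives until work-up, which prevents over-addition and keeps C5 from enolising; forming the benzylic Grignard reagent cold and dilute suppresses Wurtz coupling. This forms the C6–C7 bond.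

Step 8
Reactants: 16 2-[4-(benzyloxy)phenyl]-1-[(2S,6S)-6-[4-(benzyloxy)-3-methoxyphenyl]-3,6-dihydro-2H-pyran-2-yl]ethan-1-one
Product: 17 (1S)-2-[4-(benzyloxy)phenyl]-1-[(2S,6S)-6-[4-(benzyloxy)-3-methoxyphenyl]-3,6-dihydro-2H-pyran-2-yl]ethan-1-ol
Conditions: LiBH(s-Bu)3 (L-Selectride), THF, −78 °C
Reagents that add atoms: none
Why: Felkin–Anh reduction of an α-alkoxy ketone: with the ring C–O bond antiperiplanar to the incoming bulky, non-chelating hydride, attack past the C5 hydrogen should give the 5,6-syn alcohol, which is the (6S) carbinol of the target; C6 is set by C5.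

Step 9
Reactants: 17 (1S)-2-[4-(benzyloxy)phenyl]-1-[(2S,6S)-6-[4-(benzyloxy)-3-methoxyphenyl]-3,6-dihydro-2H-pyran-2-yl]ethan-1-ol
Product: 18 (2S,6S)-2-{(1S)-1-(benzyloxy)-2-[4-(benzyloxy)phenyl]ethyl}-6-[4-(benzyloxy)-3-methoxyphenyl]-3,6-dihydro-2H-pyran
Conditions: NaH, BnBr, Bu4NI (cat.), THF/DMF, 0 °C to rt
Reagents that add atoms: benzyl bromide, BrCc1ccccc1
Why: Williamson etherification; the benzyl ether keeps the C6 oxygen from adding to the alkene under palladium in step 10, makes the C5 substituent bulkier for step 11 and leaves in the final hydrogenolysis. The substrate has no base-sensitive site at this stage.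

Step 10
Reactants: 18 (2S,6S)-2-{(1S)-1-(benzyloxy)-2-[4-(benzyloxy)phenyl]ethyl}-6-[4-(benzyloxy)-3-methoxyphenyl]-3,6-dihydro-2H-pyran
Product: 19 (2S,6S)-2-[4-(benzyloxy)-3-methoxyphenyl]-6-{(1S)-1-(benzyloxy)-2-[4-(benzyloxy)phenyl]ethyl}oxan-4-one
Conditions: PdCl2 (10 mol%), CuCl (1 equiv), O2 (1 atm), DMF/H2O (7:1), rt
Reagents that add atoms: water, O
Why: Tsuji–Wacker oxidation: divalent palladium activates the alkene and water attacks the carbon remote from the allylic ring oxygen (C3), because the C1–O bond disfavours positive charge at C2; β-hydride elimination and tautomerisation give the oxan-4-one. Room temperature and a short reaction time limit acid-promoted opening of the β-alkoxy ketone.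

Step 11
Reactants: 19 (2S,6S)-2-[4-(benzyloxy)-3-methoxyphenyl]-6-{(1S)-1-(benzyloxy)-2-[4-(benzyloxy)phenyl]ethyl}oxan-4-one
Product: 20 (2S,4S,6S)-2-[4-(benzyloxy)-3-methoxyphenyl]-6-{(1S)-1-(benzyloxy)-2-[4-(benzyloxy)phenyl]ethyl}oxan-4-ol
Conditions: LiBH(s-Bu)3 (L-Selectride), THF, −78 °C
Reagents that add atoms: none
Why: Substrate-controlled reduction by a bulky hydride, which attacks a six-membered ketone equatorially; the trans ketone is expected to react through the chair with the branched C5 substituent equatorial and the aryl group axial (Curtin–Hammett), so hydride arrives anti to the aryl group and the C3 hydroxyl ends cis to it. The product then relaxes to the chair with aryl and hydroxyl equatorial.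

Step 12
Reactants: 20 (2S,4S,6S)-2-[4-(benzyloxy)-3-methoxyphenyl]-6-{(1S)-1-(benzyloxy)-2-[4-(benzyloxy)phenyl]ethyl}oxan-4-ol
Product: 21 (2S,4S,6S)-2-(4-hydroxy-3-methoxyphenyl)-6-[(1S)-1-hydroxy-2-(4-hydroxyphenyl)ethyl]oxan-4-ol
Conditions: H2 (1 atm), Pd/C (10%), EtOAc/MeOH, rt
Reagents that add atoms: none
Why: Hydrogenolysis of two aryl benzyl ethers and one alkyl benzyl ether; the ring C1–O bond is a hindered dialkyl benzylic ether and should be cleaved much more slowly, so the reaction is stopped once hydrogen uptake for three benzyl groups is complete. No stereocentre is affected.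

## Compound list

1 | tert-butyldimethyl{[(2E)-3-(4,4,5,5-tetramethyl-1,3,2-dioxaborolan-2-yl)prop-2-en-1-yl]oxy}silane | CC(C)(C)[Si](C)(C)OC/C=C/B1OC(C)(C)C(C)(C)O1 | starting material
2 | tert-butyldimethyl{[(1E)-3-(4,4,5,5-tetramethyl-1,3,2-dioxaborolan-2-yl)prop-1-en-1-yl]oxy}silane | CC(C)(C)[Si](C)(C)O/C=C/CB1OC(C)(C)C(C)(C)O1 | intermediate
3 | 4-(benzyloxy)-3-methoxybenzaldehyde | COc1cc(C=O)ccc1OCc1ccccc1 | starting material
4 | 2-{[(1R,2S)-1-[4-(benzyloxy)-3-methoxyphenyl]-2-[(tert-butyldimethylsilyl)oxy]but-3-en-1-yl]oxy}-4,4,5,5-tetramethyl-1,3,2-dioxaborolane | COc1cc([C@@H](OB2OC(C)(C)C(C)(C)O2)[C@@H](O[Si](C)(C)C(C)(C)C)C=C)ccc1OCc1ccccc1 | intermediate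
5 | (1R,2S)-1-[4-(benzyloxy)-3-methoxyphenyl]-2-[(tert-butyldimethylsilyl)oxy]but-3-en-1-ol | COc1cc([C@@H](O)[C@@H](O[Si](C)(C)C(C)(C)C)C=C)ccc1OCc1ccccc1 | intermediate
6 | ethyl 2-{[(1R,2S)-1-[4-(benzyloxy)-3-methoxyphenyl]-2-[(tert-butyldimethylsilyl)oxy]but-3-en-1-yl]oxy}acetate | COc1cc([C@@H](OCC(=O)OCC)[C@@H](O[Si](C)(C)C(C)(C)C)C=C)ccc1OCc1ccccc1 | intermediate
7 | ethyl 2-{[(1R,2S)-1-[4-(benzyloxy)-3-methoxyphenyl]-2-hydroxybut-3-en-1-yl]oxy}acetate | COc1cc([C@@H](OCC(=O)OCC)[C@@H](O)C=C)ccc1OCc1ccccc1 | intermediate
8 | (5R,6S)-5-[4-(benzyloxy)-3-methoxyphenyl]-6-ethenyl-1,4-dioxan-2-one | COc1cc([C@H]2OCC(=O)O[C@H]2C=C)ccc1OCc1ccccc1 | intermediate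
9 | {[(5R,6S)-5-[4-(benzyloxy)-3-methoxyphenyl]-6-ethenyl-5,6-dihydro-1,4-dioxin-2-yl]oxy}trimethylsilane | COc1cc([C@H]2OC=C(O[Si](C)(C)C)O[C@H]2C=C)ccc1OCc1ccccc1 | intermediate
10 | trimethylsilyl (2S,6S)-6-[4-(benzyloxy)-3-methoxyphenyl]-3,6-dihydro-2H-pyran-2-carboxylate | COc1cc([C@@H]2C=CC[C@@H](C(=O)O[Si](C)(C)C)O2)ccc1OCc1ccccc1 | intermediate
11 | (2S,6S)-6-[4-(benzyloxy)-3-methoxyphenyl]-3,6-dihydro-2H-pyran-2-carboxylic acid | COc1cc([C@@H]2C=CC[C@@H](C(=O)O)O2)ccc1OCc1ccccc1 | intermediate
12 | [(2S,6S)-6-[4-(benzyloxy)-3-methoxyphenyl]-3,6-dihydro-2H-pyran-2-yl](1H-imidazol-1-yl)methanone | COc1cc([C@@H]2C=CC[C@@H](C(=O)n3ccnc3)O2)ccc1OCc1ccccc1 | intermediate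
13 | (2S,6S)-6-[4-(benzyloxy)-3-methoxyphenyl]-N-methoxy-N-methyl-3,6-dihydro-2H-pyran-2-carboxamide | COc1cc([C@@H]2C=CC[C@@H](C(=O)N(C)OC)O2)ccc1OCc1ccccc1 | intermediate
14 | 4-(benzyloxy)benzyl chloride | ClCc1ccc(OCc2ccccc2)cc1 | starting material
15 | [4-(benzyloxy)benzyl]magnesium chloride | Cl[Mg]Cc1ccc(OCc2ccccc2)cc1 | intermediate
16 | 2-[4-(benzyloxy)phenyl]-1-[(2S,6S)-6-[4-(benzyloxy)-3-methoxyphenyl]-3,6-dihydro-2H-pyran-2-yl]ethan-1-one | COc1cc([C@@H]2C=CC[C@@H](C(=O)Cc3ccc(OCc4ccccc4)cc3)O2)ccc1OCc1ccccc1 | intermediate
17 | (1S)-2-[4-(benzyloxy)phenyl]-1-[(2S,6S)-6-[4-(benzyloxy)-3-methoxyphenyl]-3,6-dihydro-2H-pyran-2-yl]ethan-1-ol | COc1cc([C@@H]2C=CC[C@@H]([C@@H](O)Cc3ccc(OCc4ccccc4)cc3)O2)ccc1OCc1ccccc1 | intermediate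
18 | (2S,6S)-2-{(1S)-1-(benzyloxy)-2-[4-(benzyloxy)phenyl]ethyl}-6-[4-(benzyloxy)-3-methoxyphenyl]-3,6-dihydro-2H-pyran | COc1cc([C@@H]2C=CC[C@@H]([C@@H](OCc3ccccc3)Cc3ccc(OCc4ccccc4)cc3)O2)ccc1OCc1ccccc1 | intermediate
19 | (2S,6S)-2-[4-(benzyloxy)-3-methoxyphenyl]-6-{(1S)-1-(benzyloxy)-2-[4-(benzyloxy)phenyl]ethyl}oxan-4-one | COc1cc([C@@H]2CC(=O)C[C@@H]([C@@H](OCc3ccccc3)Cc3ccc(OCc4ccccc4)cc3)O2)ccc1OCc1ccccc1 | intermediate
20 | (2S,4S,6S)-2-[4-(benzyloxy)-3-methoxyphenyl]-6-{(1S)-1-(benzyloxy)-2-[4-(benzyloxy)phenyl]ethyl}oxan-4-ol | COc1cc([C@@H]2C[C@H](O)C[C@@H]([C@@H](OCc3ccccc3)Cc3ccc(OCc4ccccc4)cc3)O2)ccc1OCc1ccccc1 | intermediate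
21 | (2S,4S,6S)-2-(4-hydroxy-3-methoxyphenyl)-6-[(1S)-1-hydroxy-2-(4-hydroxyphenyl)ethyl]oxan-4-ol | COc1cc([C@@H]2C[C@H](O)C[C@@H]([C@@H](O)Cc3ccc(O)cc3)O2)ccc1O | target

## Step count and least certain steps

Total: 12 steps. Longest linear sequence: 12 steps (1 to 21); aldehyde 3 and chloride 14 are purchased and enter in steps 2 and 7.

**Step 5 (key step).** The enolate may fragment (opening of the lactone by β-elimination) or be silylated on carbon before the ketene acetal is secured, and the shift may be slow if the vinyl group cannot reach the pseudoaxial position, so that desilylation on work-up returns 8. The fallback builds the same ring by metathesis and sets out from aldehyde 3.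
- Amino-alcohol-catalysed addition of divinylzinc, Zn(CH=CH2)2, gives (1S)-1-[4-(benzyloxy)-3-methoxyphenyl]prop-2-en-1-ol F1.
- The sodium alkoxide of F1 displaces, with inversion, the triflate of ethyl (2R)-2-{[(trifluoromethyl)sulfonyl]oxy}pent-4-enoate F2. F2 is made from the corresponding hydroxy ester, which is obtainable from D-allylglycine. The product is ethyl (2S)-2-{[(1S)-1-[4-(benzyloxy)-3-methoxyphenyl]prop-2-en-1-yl]oxy}pent-4-enoate F3.
- Ring-closing metathesis with the second-generation Grubbs catalyst, (H2IMes)(PCy3)Cl2Ru=CHPh, gives ethyl (2S,6S)-6-[4-(benzyloxy)-3-methoxyphenyl]-3,6-dihydro-2H-pyran-2-carboxylate F4.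
- LiOH saponification returns the route at acid 11.

**Step 2.** The acid catalyst may protonate the silyl enol ether of 2 and cause its loss before allylboration, or enantiofacial control may be poor with the oxygenated allyl unit. The fallback moves the chirality from the catalyst onto boron and sets out from boronate 2.
- Transesterification with diisopropyl (2R,3R)-tartrate gives diisopropyl (4R,5R)-2-[(2E)-3-{[tert-butyl(dimethyl)silyl]oxy}prop-2-en-1-yl]-1,3,2-dioxaborolane-4,5-dicarboxylate F5.
- F5 adds to 3 without catalyst at −78 °C (PhMe, 4 Å MS) through the same chair, the (R,R)-tartrate being expected to favour the Si face, and gives the tartrate borate ester of 5, F6.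
- Aqueous work-up of F6 returns the route at alcohol 5. The enantiomeric purity is expected to be lower and would be raised by crystallising acid 11 as an amine salt.

**Step 11.** Hydride may be delivered to the other face if the ketone reacts through the chair with the aryl group equatorial; facial selectivity here rests on a conformational argument. The fallback sets out from ketone 19 and does not depend on the sense of the reduction.
- The C4 epimer (2S,4R,6S)-2-[4-(benzyloxy)-3-methoxyphenyl]-6-{(1S)-1-(benzyloxy)-2-[4-(benzyloxy)phenyl]ethyl}oxan-4-ol F7 is taken on. It is formed in that case, or deliberately with NaBH4.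
- Mitsunobu inversion with 4-nitrobenzoic acid, PPh3 and diisopropyl azodicarboxylate gives the (2S,4S,6S) 4-nitrobenzoate F8.
- K2CO3 in MeOH returns the route at alcohol 20.

**Step 10.** Hydroxypalladation of the internal alkene may be slow, palladium hydride may move the double bond, and the acid formed may open the β-alkoxy ketone and let it re-close as the cis ring. The fallback sets out from alkene 18 and uses a different electrophile with the same regiochemical bias.
- Oxymercuration with Hg(OAc)2 in THF/H2O gives the 3-(acetoxymercurio)oxan-4-ol F9.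
- NaBH4/NaOH demercuration gives the oxan-4-ol F10 as either C4 epimer.
- Dess–Martin periodinane oxidises F10, returning the route at ketone 19.

**Step 8.** Lithium chelation between the ring oxygen and the carbonyl may erode the Felkin–Anh preference, and hydride may act as a base on the acidic benzylic CH2. The fallback sets out from amide 13 and reaches the same diastereomer by the opposite control element.
- Reduction with i-Bu2AlH gives (2S,6S)-6-[4-(benzyloxy)-3-methoxyphenyl]-3,6-dihydro-2H-pyran-2-carbaldehyde F11.
- Grignard reagent 15 is added to F11 in the presence of MgBr2·OEt2 under chelation control, which for a carbon nucleophile gives the same 5,6-syn carbinol and returns the route at alcohol 17.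

## Further compounds

F1 | step 5 | (1S)-1-[4-(benzyloxy)-3-methoxyphenyl]prop-2-en-1-ol | COc1cc([C@@H](O)C=C)ccc1OCc1ccccc1
F2 | step 5 | ethyl (2R)-2-{[(trifluoromethyl)sulfonyl]oxy}pent-4-enoate | CCOC(=O)[C@@H](CC=C)OS(=O)(=O)C(F)(F)F
F3 | step 5 | ethyl (2S)-2-{[(1S)-1-[4-(benzyloxy)-3-methoxyphenyl]prop-2-en-1-yl]oxy}pent-4-enoate | COc1cc([C@H](C=C)O[C@@H](CC=C)C(=O)OCC)ccc1OCc1ccccc1
F4 | step 5 | ethyl (2S,6S)-6-[4-(benzyloxy)-3-methoxyphenyl]-3,6-dihydro-2H-pyran-2-carboxylate | COc1cc([C@@H]2C=CC[C@@H](C(=O)OCC)O2)ccc1OCc1ccccc1
F5 | step 2 | diisopropyl (4R,5R)-2-[(2E)-3-{[tert-butyl(dimethyl)silyl]oxy}prop-2-en-1-yl]-1,3,2-dioxaborolane-4,5-dicarboxylate | CC(C)OC(=O)[C@@H]1OB(C/C=C/O[Si](C)(C)C(C)(C)C)O[C@H]1C(=O)OC(C)C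
F6 | step 2 | diisopropyl (4R,5R)-2-{[(1R,2S)-1-[4-(benzyloxy)-3-methoxyphenyl]-2-[(tert-butyldimethylsilyl)oxy]but-3-en-1-yl]oxy}-1,3,2-dioxaborolane-4,5-dicarboxylate | COc1cc([C@@H](OB2O[C@@H](C(=O)OC(C)C)[C@H](C(=O)OC(C)C)O2)[C@@H](O[Si](C)(C)C(C)(C)C)C=C)ccc1OCc1ccccc1
F7 | step 11 | (2S,4R,6S)-2-[4-(benzyloxy)-3-methoxyphenyl]-6-{(1S)-1-(benzyloxy)-2-[4-(benzyloxy)phenyl]ethyl}oxan-4-ol | COc1cc([C@@H]2C[C@@H](O)C[C@@H]([C@@H](OCc3ccccc3)Cc3ccc(OCc4ccccc4)cc3)O2)ccc1OCc1ccccc1
F8 | step 11 | (2S,4S,6S)-2-[4-(benzyloxy)-3-methoxyphenyl]-6-{(1S)-1-(benzyloxy)-2-[4-(benzyloxy)phenyl]ethyl}oxan-4-yl 4-nitrobenzoate | COc1cc([C@@H]2C[C@H](OC(=O)c3ccc(cc3)[N+](=O)[O-])C[C@@H]([C@@H](OCc3ccccc3)Cc3ccc(OCc4ccccc4)cc3)O2)ccc1OCc1ccccc1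
F9 | step 10 | {(2R,6S)-2-[4-(benzyloxy)-3-methoxyphenyl]-6-{(1S)-1-(benzyloxy)-2-[4-(benzyloxy)phenyl]ethyl}-4-hydroxyoxan-3-yl}mercury acetate (3,4-trans, either face) | COc1cc([C@@H]2C([Hg]OC(C)=O)C(O)C[C@@H]([C@@H](OCc3ccccc3)Cc3ccc(OCc4ccccc4)cc3)O2)ccc1OCc1ccccc1
F10 | step 10 | (2S,6S)-2-[4-(benzyloxy)-3-methoxyphenyl]-6-{(1S)-1-(benzyloxy)-2-[4-(benzyloxy)phenyl]ethyl}oxan-4-ol (either C4 epimer) | COc1cc([C@@H]2CC(O)C[C@@H]([C@@H](OCc3ccccc3)Cc3ccc(OCc4ccccc4)cc3)O2)ccc1OCc1ccccc1
F11 | step 8 | (2S,6S)-6-[4-(benzyloxy)-3-methoxyphenyl]-3,6-dihydro-2H-pyran-2-carbaldehyde | COc1cc([C@@H]2C=CC[C@@H](C=O)O2)ccc1OCc1ccccc1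
A1 | alternative 1 | chloroacetaldehyde | ClCC=O
A2 | alternative 1 | acetaldehyde | CC=O
A3 | alternative 1 | (4R,6S)-6-(chloromethyl)tetrahydro-2H-pyran-2,4-diol (anomeric mixture) | OC1C[C@H](O)C[C@@H](CCl)O1
A4 | alternative 2 | (3S)-3-[4-(benzyloxy)-3-methoxyphenyl]-3-[(tert-butyldimethylsilyl)oxy]propanal oxime | COc1cc([C@@H](O[Si](C)(C)C(C)(C)C)CC=NO)ccc1OCc1ccccc1
A5 | alternative 2 | (3S)-3-[4-(benzyloxy)-3-methoxyphenyl]-3-[(tert-butyldimethylsilyl)oxy]propanenitrile oxide | COc1cc([C@@H](O[Si](C)(C)C(C)(C)C)CC#[N+][O-])ccc1OCc1ccccc1
A6 | alternative 2 | 1-(benzyloxy)-4-[(2S)-2-(benzyloxy)but-3-en-1-yl]benzene | C=C[C@@H](OCc1ccccc1)Cc1ccc(OCc2ccccc2)cc1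
A7 | alternative 2 | (5R)-3-{(2S)-2-[4-(benzyloxy)-3-methoxyphenyl]-2-[(tert-butyldimethylsilyl)oxy]ethyl}-5-{(1S)-1-(benzyloxy)-2-[4-(benzyloxy)phenyl]ethyl}-4,5-dihydro-1,2-oxazole | COc1cc([C@@H](O[Si](C)(C)C(C)(C)C)CC2=NO[C@@H]([C@@H](OCc3ccccc3)Cc3ccc(OCc4ccccc4)cc3)C2)ccc1OCc1ccccc1
A8 | alternative 3 | (2S)-2-(benzyloxy)-3-[4-(benzyloxy)phenyl]propanal | O=C[C@@H](OCc1ccccc1)Cc1ccc(OCc2ccccc2)cc1
A9 | alternative 3 | (1E)-1-methoxy-3-(trimethylsilyloxy)buta-1,3-diene | CO/C=C/C(=C)O[Si](C)(C)C
A10 | alternative 3 | (2S)-2-{(1S)-1-(benzyloxy)-2-[4-(benzyloxy)phenyl]ethyl}-2,3-dihydro-4H-pyran-4-one | C1=CC(=O)C[C@@H]([C@@H](OCc2ccccc2)Cc2ccc(OCc3ccccc3)cc2)O1
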